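**Retrosynthetic overview**
- The target is a 6,6'-linked dimer of an all-cis (2R,3R,4R) flavan-3,4-diol and its (2R,3R,4S) C4 epimer; the last operations are deprotections.
- Key cut: the C6–C6' biaryl bond. Both carbons are nucleophilic arene positions (ortho to O7, para to O1). One partner, with a free 7-OH, is oxidised by PhI(OAc)2 to an o-quinol acetate (a masked phenoxenium, the enolonium equivalent of the phenol) and arylates C6 of the 7-O-protected partner.
- Both partners are the same all-cis monomer. The 4S centre is made after the coupling: only the half with the free 7-OH can form a p-quinone methide and take up water anti to O3.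
- Monomer: a flavonol from gallacetophenone and 4-(benzyloxy)benzaldehyde (Claisen–Schmidt, then Algar–Flynn–Oyamada), followed by one asymmetric all-cis hydrogenation that sets C2, C3 and C4.
- Ring order: rings A and B bought, ring C closed in the flavonol step, stereotriad set, biaryl A–A' bond made, deprotection.

Assumption: the (R,R) ligand in step 5 is taken to deliver hydrogen to the face that gives the 2R series; if the sense is opposite on this substrate, its (S,S) enantiomer is used and nothing else changes.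

**Step 1**
Reactants: 1 2',3',4'-trihydroxyacetophenone (gallacetophenone)
Product: 2 ketone 1-[4-(benzyloxymethoxy)-2,3-dihydroxyphenyl]ethan-1-one
Conditions: BOMCl (1.05 equiv), i-Pr2NEt (1.1 equiv), CH2Cl2, 0 °C → rt
Reagents that add atoms: benzyl chloromethyl ether, ClCOCc1ccccc1
Why: The 4-OH (para to the acetyl group, most acidic, not chelated) is alkylated selectively under amine base (regioselective Williamson-type O-alkylation), giving a BOM acetal that can later be cleaved selectively or by hydrogenolysis.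

**Step 2**
Reactants: 2 ketone 1-[4-(benzyloxymethoxy)-2,3-dihydroxyphenyl]ethan-1-one
Product: 3 ketone 1-[3-(benzyloxy)-4-(benzyloxymethoxy)-2-hydroxyphenyl]ethan-1-one
Conditions: BnBr (1.1 equiv), K2CO3 (1.2 equiv), DMF, rt
Reagents that add atoms: benzyl bromide, BrCc1ccccc1
Why: The 2-OH is held in a hydrogen bond to the ketone, so Williamson etherification takes place at the 3-OH only; this oxygen becomes the 8-O-benzyl group needed for the later phenol oxidation.

**Step 3**
Reactants: 3 ketone 1-[3-(benzyloxy)-4-(benzyloxymethoxy)-2-hydroxyphenyl]ethan-1-one; 4 4-(benzyloxy)benzaldehyde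
Product: 6 flavonol 3-hydroxy-8-(benzyloxy)-7-(benzyloxymethoxy)-2-[4-(benzyloxy)phenyl]-4H-chromen-4-one, via 2'-hydroxychalcone 5 (not isolated)
Conditions: KOH (50% aq.), EtOH, rt, 24 h; then NaOH (aq.), H2O2 (30%), 0 °C → rt
Reagents that add atoms: hydrogen peroxide, OO
Why: Claisen–Schmidt condensation followed in the same pot by Algar–Flynn–Oyamada oxidative cyclisation closes ring C; a 2'-hydroxychalcone without a 6'-substituent gives the flavonol rather than an aurone, and benzyl ethers and the BOM acetal are stable to alkaline peroxide.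

**Step 4**
Reactants: 6 flavonol 3-hydroxy-8-(benzyloxy)-7-(benzyloxymethoxy)-2-[4-(benzyloxy)phenyl]-4H-chromen-4-one
Product: 7 flavone carbonate 8-(benzyloxy)-7-(benzyloxymethoxy)-2-[4-(benzyloxy)phenyl]-4-oxo-4H-chromen-3-yl methyl carbonate
Conditions: ClCO2Me (1.5 equiv), Et3N (2 equiv), DMAP (5 mol %), CH2Cl2, 0 °C
Reagents that add atoms: methyl chloroformate, COC(Cl)=O
Why: O-acylation masks the acidic, chelating 3-OH so that it cannot bind the hydrogenation catalyst, and it installs the carbonyl carbon that becomes the cyclic carbonate in step 5.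

**Step 5**
Reactants: 7 flavone carbonate 8-(benzyloxy)-7-(benzyloxymethoxy)-2-[4-(benzyloxy)phenyl]-4-oxo-4H-chromen-3-yl methyl carbonate
Product: 9 cyclic 3,4-carbonate of all-cis (2R,3R,4R)-8-(benzyloxy)-7-(benzyloxymethoxy)-2-[4-(benzyloxy)phenyl]chromane-3,4-diol, via all-cis 4-hydroxy 3-methyl carbonate 8 (not isolated)
Conditions: H2 (100 bar), [Ru(cod)(2-methylallyl)2] (5 mol %), (R,R)-1,3-bis[1-(naphthalen-1-yl)ethyl]imidazolinium tetrafluoroborate (SINpEt·HBF4, 10 mol %), KOt-Bu (10 mol %, catalyst pre-formed), toluene, 25 °C, 24 h; vent; then DBU (0.2 equiv), rt, 1 h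
Reagents that add atoms: none
Why: Proposed new method: ruthenium–N-heterocyclic-carbene catalysts hydrogenate flavones enantioselectively to cis-flavan-4-ols (syn addition to C2=C3, then C4=O), and heterogeneous hydrogenation of flavonols is known to give all-cis 3,4-diols; on this 3-acyloxyflavone the syn addition should set 2,3-cis, the ketone should be reduced anti to the axial 3-O group to set 3,4-cis, and the ligand should fix the absolute sense as (2R,3R,4R), after which the cis-4-hydroxyl displaces methoxide from the neighbouring methyl carbonate (5-exo transcarbonation) to give the cyclic carbonate.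

**Step 6**
Reactants: 9 cyclic 3,4-carbonate of all-cis (2R,3R,4R)-8-(benzyloxy)-7-(benzyloxymethoxy)-2-[4-(benzyloxy)phenyl]chromane-3,4-diol
Product: 10 cyclic 3,4-carbonate of all-cis (2R,3R,4R)-8-(benzyloxy)-2-[4-(benzyloxy)phenyl]chromane-3,4,7-triol (free 7-OH)
Conditions: TMSOTf (2 equiv), 2,2'-bipyridyl (3 equiv), CH2Cl2, 0 °C → rt; then H2O, pH 7 work-up
Reagents that add atoms: none
Why: The silyl triflate–bipyridyl pair cleaves only the acetal-type BOM ether (through a pyridinium and silyl ether that hydrolyse on work-up), leaving benzyl ethers and the benzylic carbonate; the medium is never basic, so the p-hydroxybenzylic carbonate cannot eliminate and no stereocentre is touched.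

**Step 7**
Reactants: 10 cyclic 3,4-carbonate of all-cis (2R,3R,4R)-8-(benzyloxy)-2-[4-(benzyloxy)phenyl]chromane-3,4,7-triol; 9 cyclic 3,4-carbonate of all-cis (2R,3R,4R)-8-(benzyloxy)-7-(benzyloxymethoxy)-2-[4-(benzyloxy)phenyl]chromane-3,4-diol
Product: 12 6,6'-bichromane bis(3,4-cyclic carbonate) with both halves all-cis (2R,3S,4R); one half 7-OH/8-OBn/4'-OBn and the other half 7-OBOM/8-OBn/4'-OBn, via o-quinol acetate 11 (not isolated)
Conditions: 10, PhI(OAc)2 (1.05 equiv), CH2Cl2, −78 → −40 °C, 30 min; then 9 (1.3 equiv), HFIP/CH2Cl2 (4:1), −40 → 0 °C; pH 7 work-up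
Reagents that add atoms: none
Why: Trivalent-iodine oxidation dearomatises phenol 10 to o-quinol acetate 11, a masked phenoxenium that makes the normally nucleophilic C6 electrophilic (enolonium equivalent); in HFIP acetate ionises and, with the para (C4a) and other ortho (C8) positions blocked, the cation is attacked at C6 by the most nucleophilic carbon of 9 (C6, para to O1 and ortho to O7) and rearomatises to the biaryl (oxidative phenol–arene cross-coupling of the quinone-monoketal arylation type), forming no stereocentre and excluding homocoupling because 10 is fully oxidised before 9 is added.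

**Step 8**
Reactants: 12 6,6'-bichromane bis(3,4-cyclic carbonate) with both halves all-cis (2R,3S,4R)
Product: 14 (2R,2'R,3R,3'R,4R,4'S)-6,6'-bichromane-3,3',4,4'-tetraol; the 4R half 7-OBOM/8-OBn/4'-OBn and the 4'S half 7'-OH/8'-OBn/4''-OBn, via p-quinone methide 13 (not isolated)
Conditions: Et3N (5 equiv), THF/H2O (1:1), 0 °C → rt, 2 h; then LiOH (4 equiv), rt, 1 h; aq. NH4Cl
Reagents that add atoms: water, O
Why: Proposed new method: in the half with the free 7-OH the phenoxide expels the para-benzylic carbonate oxygen (1,6-elimination, as in the self-immolation of p-hydroxybenzyl carbonates) to give quinone methide 13, and water adds at C4 anti to the pseudo-axial 3-O substituent (the 3,4-trans selectivity known for nucleophilic capture at C4 of 2,3-cis flavans) to give 4S after loss of CO2, whereas the half without a free phenol cannot eliminate and its carbonate is saponified by acyl–oxygen cleavage with retention (4R).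

**Step 9**
Reactants: 14 (2R,2'R,3R,3'R,4R,4'S)-6,6'-bichromane-3,3',4,4'-tetraol carrying four benzyl ethers and one BOM ether
Product: 15 (2R,2'R,3R,3'R,4R,4'S)-2,2'-bis(4-hydroxyphenyl)-[6,6'-bichromane]-3,3',4,4',7,7',8,8'-octol (target)
Conditions: H2 (1 atm), Pd(OH)2/C (20 wt %), THF/MeOH (1:1), rt; filter and concentrate under argon
Reagents that add atoms: none
Why: Neutral hydrogenolysis removes the four O-benzyl groups and the BOM acetal (the hemiformal collapses to the phenol) without acid or base, so the labile benzylic 4-OH centres are neither epimerised nor, under these buffer-free neutral conditions, reduced.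

**Compound list**
1 | 2',3',4'-trihydroxyacetophenone (gallacetophenone) | CC(=O)c1ccc(O)c(O)c1O | starting material
2 | 1-[4-(benzyloxymethoxy)-2,3-dihydroxyphenyl]ethan-1-one | CC(=O)c1ccc(OCOCc2ccccc2)c(O)c1O | intermediate
3 | 1-[3-(benzyloxy)-4-(benzyloxymethoxy)-2-hydroxyphenyl]ethan-1-one | CC(=O)c1ccc(OCOCc2ccccc2)c(OCc2ccccc2)c1O | intermediate
4 | 4-(benzyloxy)benzaldehyde | O=Cc1ccc(OCc2ccccc2)cc1 | starting material
5 | (E)-1-[3-(benzyloxy)-4-(benzyloxymethoxy)-2-hydroxyphenyl]-3-[4-(benzyloxy)phenyl]prop-2-en-1-one (not isolated) | O=C(/C=C/c1ccc(OCc2ccccc2)cc1)c1ccc(OCOCc2ccccc2)c(OCc2ccccc2)c1O | intermediate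
6 | 3-hydroxy-8-(benzyloxy)-7-(benzyloxymethoxy)-2-[4-(benzyloxy)phenyl]-4H-chromen-4-one | O=c1c(O)c(-c2ccc(OCc3ccccc3)cc2)oc2c(OCc3ccccc3)c(OCOCc3ccccc3)ccc12 | intermediate
7 | 8-(benzyloxy)-7-(benzyloxymethoxy)-2-[4-(benzyloxy)phenyl]-4-oxo-4H-chromen-3-yl methyl carbonate | COC(=O)Oc1c(-c2ccc(OCc3ccccc3)cc2)oc2c(OCc3ccccc3)c(OCOCc3ccccc3)ccc2c1=O | intermediate
8 | (2R,3R,4R)-8-(benzyloxy)-7-(benzyloxymethoxy)-2-[4-(benzyloxy)phenyl]-4-hydroxychroman-3-yl methyl carbonate, all-cis (not isolated) | c1ccccc1COc1ccc([C@H]2Oc3c(ccc(OCOCc4ccccc4)c3OCc3ccccc3)[C@@H](O)[C@H]2OC(=O)OC)cc1 | intermediate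
9 | cyclic 3,4-carbonate of all-cis (2R,3R,4R)-8-(benzyloxy)-7-(benzyloxymethoxy)-2-[4-(benzyloxy)phenyl]chromane-3,4-diol | c1ccccc1COc1ccc([C@H]2Oc3c(ccc(OCOCc4ccccc4)c3OCc3ccccc3)[C@@H](OC(=O)O4)[C@H]24)cc1 | intermediate
10 | cyclic 3,4-carbonate of all-cis (2R,3R,4R)-8-(benzyloxy)-2-[4-(benzyloxy)phenyl]chromane-3,4,7-triol | c1ccccc1COc1ccc([C@H]2Oc3c(ccc(O)c3OCc3ccccc3)[C@@H](OC(=O)O4)[C@H]24)cc1 | intermediate
11 | o-quinol acetate of 10: 8-acetoxy-8-(benzyloxy)-7-oxo-7,8-dihydro ring A, C8 epimers (not isolated) | c1ccccc1COc1ccc([C@H]2OC3=C(C=CC(=O)C3(OC(C)=O)OCc3ccccc3)[C@@H](OC(=O)O4)[C@H]24)cc1 | intermediate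
12 | 6,6'-bichromane bis(3,4-cyclic carbonate), both halves all-cis (2R,3S,4R); one half 7-OH, the other 7-OBOM; 8,8'-di-OBn; both 4-(benzyloxy)phenyl | c1ccccc1COc1ccc([C@H]2Oc3c(cc(-c4cc5c(c(OCc6ccccc6)c4O)O[C@H](c4ccc(OCc6ccccc6)cc4)[C@H](OC(=O)O6)[C@@H]56)c(OCOCc4ccccc4)c3OCc3ccccc3)[C@@H](OC(=O)O4)[C@H]24)cc1 | intermediate
13 | p-quinone methide of the phenolic half of 12 (C4=C4a, C7=O, 3-O-carbonic acid); other half unchanged (not isolated) | c1ccccc1COc1ccc([C@H]2Oc3c(cc(C4=CC5=C[C@@H](OC(=O)O)[C@@H](c6ccc(OCc7ccccc7)cc6)OC5=C(OCc5ccccc5)C4=O)c(OCOCc4ccccc4)c3OCc3ccccc3)[C@@H](OC(=O)O4)[C@H]24)cc1 | intermediate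
14 | (2R,2'R,3R,3'R,4R,4'S)-6,6'-bichromane-3,3',4,4'-tetraol; 4R half 7-OBOM/8-OBn; 4'S half 7'-OH/8'-OBn; both 4-(benzyloxy)phenyl | c1ccccc1COc1ccc([C@H]2Oc3c(cc(-c4cc5c(c(OCc6ccccc6)c4O)O[C@H](c4ccc(OCc6ccccc6)cc4)[C@H](O)[C@H]5O)c(OCOCc4ccccc4)c3OCc3ccccc3)[C@@H](O)[C@H]2O)cc1 | intermediate
15 | (2R,2'R,3R,3'R,4R,4'S)-2,2'-bis(4-hydroxyphenyl)-[6,6'-bichromane]-3,3',4,4',7,7',8,8'-octol | Oc1ccc([C@H]2Oc3c(cc(-c4cc5c(c(O)c4O)O[C@H](c4ccc(O)cc4)[C@H](O)[C@H]5O)c(O)c3O)[C@@H](O)[C@H]2O)cc1 | target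

**Step count and risks**
Total: 9 steps. Longest linear sequence: 9 steps (1 → 2 → 3 → 6 → 7 → 9 → 10 → 12 → 14 → 15); the two coupling partners 9 and 10 come from the same line.

Most likely to fail:

- **Step 5 (asymmetric all-cis hydrogenation).** The tetrasubstituted 3-acyloxy enone may react slowly, with low ee, or epimerise at C3 before the ketone is reduced. The fallback sets out from 6 and comes back at 9, replacing asymmetric catalysis by substrate-controlled reduction and a covalent auxiliary. Flavonol 6 is hydrogenated over Raney Ni (H2 50 bar, EtOH/THF, 50 °C), the classical all-cis reduction of flavonols, to the racemic all-cis 3,4-diol F1. (−)-Menthyl chloroformate and pyridine acylate the pseudo-equatorial 4-OH and give the (2R,3S,4R)-configured 4-O-menthyloxycarbonyl diol F2 and its (2S,3R,4S)-configured diastereomer F3, which are separated by chromatography or crystallisation. DBU in THF then closes F2 to 9; the auxiliary supplies the carbonate carbon.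

- **Step 7 (oxidative biaryl coupling).** The o-quinol acetate may dimerise, lose H4 to give the 4-ketone, or be attacked too slowly by the aryl ether. The fallback sets out from 9 and 10 and comes back at 12, keeping the reversed polarity but placing it on the other partner. Monomer 9 reacts at C6 with [hydroxy(tosyloxy)iodo]mesitylene in CF3CH2OH to give the aryl(mesityl)iodonium tosylate F4, an aryl cation equivalent. F4 then arylates phenol 10 at C6 (ortho to OH, para to the ring oxygen) with Cu(OTf)2 (10 mol %) and 2,6-di-tert-butylpyridine in 1,2-dichloroethane at 60 °C to give 12. O-arylation of the phenol is the risk of this variant.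

- **Step 8 (quinone-methide inversion during carbonate removal).** Direct saponification of the phenolic half (retention, 4R) may compete with elimination, or hydration may not be fully anti. The fallback sets out from 8 (isolated by leaving out DBU in step 5) and comes back at 14, setting 4S by SN2 before the coupling. Mitsunobu inversion of 8 with 4-nitrobenzoic acid, PPh3 and DIAD gives the (2R,3S,4S) 4-nitrobenzoate F5. TMSOTf/2,2'-bipyridyl then frees the phenol to give 7-hydroxy ester F6. F6 is oxidised with PhI(OAc)2 to its o-quinol acetate F7 and coupled with 9 in HFIP as in step 7 to give the mixed dimer F8. LiOH in THF/H2O removes all acyl groups to give 14; the phenolic half ends up 3,4-trans whether its ester is cleaved directly or through the quinone methide.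

**Further compounds**
F1 | step 5 | rac-(2R*,3R*,4R*)-8-(benzyloxy)-7-(benzyloxymethoxy)-2-[4-(benzyloxy)phenyl]chromane-3,4-diol, all-cis (one enantiomer drawn) | c1ccccc1COc1ccc([C@H]2Oc3c(ccc(OCOCc4ccccc4)c3OCc3ccccc3)[C@@H](O)[C@H]2O)cc1
F2 | step 5 | (2R,3S,4R)-8-(benzyloxy)-7-(benzyloxymethoxy)-2-[4-(benzyloxy)phenyl]-3-hydroxychroman-4-yl (1R,2S,5R)-menthyl carbonate | c1ccccc1COc1ccc([C@H]2Oc3c(ccc(OCOCc4ccccc4)c3OCc3ccccc3)[C@@H](OC(=O)O[C@@H]4C[C@H](C)CC[C@H]4C(C)C)[C@H]2O)cc1
F3 | step 5 | (2S,3R,4S)-8-(benzyloxy)-7-(benzyloxymethoxy)-2-[4-(benzyloxy)phenyl]-3-hydroxychroman-4-yl (1R,2S,5R)-menthyl carbonate | c1ccccc1COc1ccc([C@@H]2Oc3c(ccc(OCOCc4ccccc4)c3OCc3ccccc3)[C@H](OC(=O)O[C@@H]4C[C@H](C)CC[C@H]4C(C)C)[C@@H]2O)cc1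
F4 | step 7 | (C6 of 9)(mesityl)iodonium tosylate | c1ccccc1COc1ccc([C@H]2Oc3c(cc([I+]c4c(C)cc(C)cc4C)c(OCOCc4ccccc4)c3OCc3ccccc3)[C@@H](OC(=O)O4)[C@H]24)cc1.Cc1ccc(S(=O)(=O)[O-])cc1
F5 | step 8 | (2R,3S,4S)-8-(benzyloxy)-7-(benzyloxymethoxy)-2-[4-(benzyloxy)phenyl]-3-(methoxycarbonyloxy)chroman-4-yl 4-nitrobenzoate | c1ccccc1COc1ccc([C@H]2Oc3c(ccc(OCOCc4ccccc4)c3OCc3ccccc3)[C@H](OC(=O)c3ccc(cc3)[N+](=O)[O-])[C@H]2OC(=O)OC)cc1
F6 | step 8 | (2R,3S,4S)-8-(benzyloxy)-2-[4-(benzyloxy)phenyl]-7-hydroxy-3-(methoxycarbonyloxy)chroman-4-yl 4-nitrobenzoate | c1ccccc1COc1ccc([C@H]2Oc3c(ccc(O)c3OCc3ccccc3)[C@H](OC(=O)c3ccc(cc3)[N+](=O)[O-])[C@H]2OC(=O)OC)cc1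
F7 | step 8 | o-quinol acetate of F6 (8-acetoxy-8-benzyloxy-7-oxo ring A, C8 epimers) | c1ccccc1COc1ccc([C@H]2OC3=C(C=CC(=O)C3(OC(C)=O)OCc3ccccc3)[C@H](OC(=O)c3ccc(cc3)[N+](=O)[O-])[C@H]2OC(=O)OC)cc1
F8 | step 8 | 6,6'-biaryl of F6 and 9: phenolic half (2R,3S,4S) with 3-O-methyl carbonate and 4-O-(4-nitrobenzoate); other half all-cis cyclic carbonate with 7-OBOM | c1ccccc1COc1ccc([C@H]2Oc3c(cc(-c4cc5c(c(OCc6ccccc6)c4O)O[C@H](c4ccc(OCc6ccccc6)cc4)[C@H](OC(=O)OC)[C@H]5OC(=O)c4ccc(cc4)[N+](=O)[O-])c(OCOCc4ccccc4)c3OCc3ccccc3)[C@@H](OC(=O)O4)[C@H]24)cc1
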